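## Compound numbering

Locants follow the drimane convention: ring A = C1–C5 and C10, ring B = C5–C10, C11 = OCH2 on C9, C12 = CH3 on C8, C15 = CH3 on C10. α is the face of H-5, β the face of the C10 methyl.

1 2-methylcyclohex-2-en-1-one · 2 ketene silyl acetal of methyl isobutyrate · 3 methyl acrylate · 4 C9=C10 enol silane · 5 ketene silyl acetal of the double adduct · 6 keto diester · 7 C8-methyl keto diester · 8 bicyclic β-keto ester · 9 3,9-diketone · 10 C3-dioxolane C9-ketone · 11 C8=C9 enol silane · 12 Δ7-9-enone · 13 4-methoxybenzyl alcohol · 14 Bu3SnCH2I · 15 Bu3SnCH2OPMB · 16 PMBOCH2Li · 17 tertiary allylic alcohol · 18 Δ8-7-enone PMB ether · 19 Δ8-7-enone C11 alcohol · 20 umbelliferone · 21 Δ8-7-enone aryl ether · 22 tosylhydrazone · 23 N-boryl hydrazine · 24 allylic diazene · 25 C3 ketal of the target · 26 target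

## Analysis of the target

The target 26 is a trans-fused decalin (rings A and B) linked through a CH2–O bridge to C7 of a coumarin. Ring A carries a ketone at C3 next to the gem-dimethyl carbon C4. Ring B carries a trisubstituted C7=C8 alkene with the C12 methyl, and C9 bears the aryloxymethyl group. There are three stereocentres, (5R,9R,10S) in the locants above: H-5 is α and the C10 methyl β (trans ring fusion), and H-9 is β, so the C9 side chain is α, axial and anti to the angular methyl. C9 is allylic but has no carbonyl neighbour, so this axial arrangement cannot be reached or corrected by equilibration and has to be set kinetically. The coumarin lactone does not tolerate organolithium reagents, dissolving metals or strong hydride donors, and the Δ7 alkene can migrate under strong acid. The coumarin should therefore enter late and the final deprotection must be mild. The main difficulty is steric: C5 sits between two quaternary carbons (C4 and C10), and C11 is a neopentyl-type carbon beside C10. The strategy rests on the C5–C10 pair: it maps onto the alkene of a 2-methylcyclohexenone whose carbonyl is C9, so C4 can be attached to C5 and C1 to C10 by two successive conjugate additions across that one alkene.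

## Retrosynthetic reasoning

**26 ⇐ 25.** Only the two acetal C–O bonds at C3 are cut. C3 must stay masked while ring B is treated with an organolithium, a chromium oxidant, a sulfonyl hydrazide and a boron hydride. The forward step is a mild acetal hydrolysis that leaves the Δ7 alkene, the ether and the lactone alone.

**25 ⇐ 24 ⇐ 23 ⇐ 22 ⇐ 21.** The C9–H bond is cut and the alkene is moved back from C7=C8 to C8=C9, with a carbonyl at C7. A reductive 1,3-transposition of the C7 sulfonylhydrazone 22 makes the alkene and the C9 stereocentre in one event. Hydrogen is passed from a C7 diazene (24) to C9 inside the molecule, on the face where the nitrogen sits. The forward reaction must therefore deliver hydride to C7 from the α face, so that the diazene is β and H-9 ends β.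

**21 ⇐ 19 + 20.** The C11–O bond is cut here and not in 25 or 26. In 19 C11 is a primary allylic carbinol on an sp2 carbon and is readily displaced. After the transposition it would be an axial CH2 beside quaternary C10. Coupling at this point also keeps the coumarin 20 out of the organolithium and chromium steps.

**19 ⇐ 18 ⇐ 17 ⇐ 12 + 16 (16 from 15, 15 from 13 + 14).** The C9–C11 bond is cut and the ring B carbonyl is moved back from C7 to C9. The key step leaves a carbonyl at C9. 1,2-Addition of the one-carbon oxygenated nucleophile 16 to enone 12, followed by oxidative allylic transposition of 17, converts that carbonyl into the C9–C11 bond and places oxygen at C7 for the later hydrazone. The benzylic ether in 18 comes off oxidatively without touching the ketal.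

**12 ⇐ 11 ⇐ 10 ⇐ 9.** The C7=C8 unsaturation and the C3 ketal are removed. The unsaturation is introduced only after ring A exists. An enone at C7=C8–C9 present during the ring A closure would sit within reach of the C2 ester enolate, and addition of C2 to C7 would give a bicyclo[2.2.2]octane. The cost of this order is that the ketalisation of 9 must tell C3 from C9 by substitution alone: C9 lies between quaternary C10 and methyl-bearing C8, whereas C3 has a CH2 neighbour.

**9 ⇐ 8 ⇐ 7.** The C2–C3 bond is cut (ester condensation) and one ester carbon is restored at C2. The C3 ester has no α-hydrogen, so C2 is the only carbon that can close ring A. The two chains are trans and equatorial on ring B, so the closure gives the trans-decalin without creating a new stereocentre.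

**7 ⇐ 6.** The C8–C12 bond is cut. C8 is the only enolisable α-carbon of the C9 ketone, so the alkylation is regiochemically unambiguous. Its configuration does not matter because C8 later becomes sp2.

**6 ⇐ 1 + 2 + 3.** The C4–C5 and C1–C10 bonds are cut. Both start from the C5=C10 alkene of 1. The fully substituted carbon of 2 adds to the unsubstituted β-carbon C5, and the resulting C10 enol silane 4 adds to 3. Both quaternary carbons flanking C5 are thus made by conjugate additions from three purchased components, with C5 set by a chiral Lewis acid and C10 by the new C5 substituent.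

## Alternatives that were turned down

**Alternative 1:** Ring B is cut at C7–C8 and C9–C10. In the forward direction Et2AlCl would promote an endo Diels–Alder reaction between the ring A vinyl diene A1 and the (S)-crotonyl oxazolidinone A2 to give the Δ5 bicycle A3.
- For: it is convergent, closes ring B, sets C8, C9 and C10 together under well-understood auxiliary face control, and its regiochemistry is the electronically natural one. On ring formation and convergence it is stronger than the chosen route.
- Against: the reacting diene terminus C10 is fully substituted, and the s-cis conformer of A1 is disfavoured by the clash between the vinyl group and the C4 methyls. The dienophile is β-methylated, so a bimolecular cycloaddition that forms a quaternary carbon would be slow, and the Lewis acid could ionise the ketal first.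
- Against: A3 then needs reduction of Δ5 to H-5α. The Δ7 alkene could only be installed by dehydrogenation next to the C9 acyl group and deconjugation, which erases the C8 and C9 centres the cycloaddition has just set. The ether would have to be made on a saturated, axial neopentyl C11.
- Comparison: the chosen route closes no ring in its key step, but every centre it sets survives. It also keeps a C9 carbonyl as the handle for C8, C7 and C11, and forms the ether at an allylic carbon.

**Alternative 2:** Both rings are cut at C5–C10 and C8–C9. Heating the triene A4 would let its (Z)-enoate add to the 2-siloxy diene and give the trans-fused bicycle A5.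
- For: it gives the largest gain per step (two rings, two bonds, four stereocentres), the C7 enol ether marks the site of the later alkene, and the C3 oxygen is already present.
- Against: A4 is an enantioenriched acyclic chain with a stereodefined trisubstituted (Z)-enoate, a (Z)-siloxy diene, a gem-dimethyl carbon and a carbinol centre, and needs a long linear preparation.
- Against: the C5–C10 bond has to form between a neopentyl diene terminus and a fully substituted dienophile carbon, which calls for temperatures at which the alkene geometries may not hold. Face selectivity rests on the single C3 centre.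
- Against: the C8 centre is later destroyed, the enol ether at C6=C7 is on the wrong side for a Δ7 alkene, and the C11 ester must be reduced and etherified at a hindered stage.
- Comparison: the chosen route starts from purchased materials and puts its risk into one step with separate control elements for C5 and C10.

**Alternative 3:** The C9–C10 bond is cut. Pd(PPh3)4 would ionise the (Z)-allylic carbonate A6, and the para carbon C10 of the phenol would attack the allyl terminus C9 to give the cross-conjugated dienone A7.
- For: it is catalytic, the arene supplies ring A cheaply, and A7 already holds the Δ7 alkene, the C11 oxygen and the C9 and C10 centres. It needs no later transposition, which makes it stronger than the chosen route on the endgame of ring B.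
- Against: Pd(PPh3)4 is achiral, so the absolute configuration must be transferred from the carbonate centre of A6 through a trisubstituted (Z)-allyl complex that can equilibrate before the C–C bond forms. No strong bias holds the C9 side chain anti to the C10 methyl.
- Against: A7 lacks one C4 methyl and needs reduction of C1=C2 and a reductive methylation to set C5. A6 is a 1,2,3,4-tetrasubstituted phenol with a stereodefined side chain. The coumarin cannot pass through a dissolving-metal step, so the ether would again be made last, on a hindered sp3 C11.
- Comparison: the chosen route offers established control types for C5 and C10, and sets C9 by an intramolecular hydrogen transfer after the ether is in place.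

Key step: step 1

Remark: the boron catalyst has to expose the Re face of C5 of enone 1, with the face chosen by the catalyst enantiomer.

## Route

Step 1
Reactants: 1 2-methylcyclohex-2-en-1-one; 2 1-methoxy-2-methyl-1-(trimethylsilyloxy)prop-1-ene; 3 methyl acrylate
Product: 6 methyl 3-[(1S,2R)-2-(1-methoxy-2-methyl-1-oxopropan-2-yl)-1-methyl-6-oxocyclohexyl]propanoate, via enol silane 4 (not isolated), via ketene silyl acetal 5 (not isolated)
Conditions: 3,3-diphenyl-1-(2-methylphenyl)tetrahydro-1H,3H-pyrrolo[1,2-c][1,3,2]oxazaborole·HNTf2 (20 mol%, the antipode that furnishes (R)-4), Ph3PO (25 mol%), toluene, −20 °C; then 3, Me3SiNTf2 (40 mol%), CH2Cl2, −78 → −40 °C; then 1 M HCl, THF, 0 °C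
Reagents that add atoms: none
Why: The boron Lewis acid binds the C9 carbonyl of 1, the fully substituted carbon of 2 adds to the unsubstituted β-carbon C5 through an open transition state, and silicon passes to the C9 oxygen to give the tetrasubstituted enol silane 4 (catalytic enantioselective Mukaiyama–Michael addition of a ketene silyl acetal to a cyclic enone; Ph3PO holds back free silyl cation so that the achiral silyl-catalysed path does not compete). Me3SiNTf2, added in excess over the phosphine oxide, then activates 3 and C10 of 4 attacks its β-carbon (silyl triflimide-promoted Mukaiyama–Michael addition of an enol silane to an acrylate), giving ketene silyl acetal 5, which the acidic work-up hydrolyses to 6. Taken together this is a tandem Michael–Michael three-component coupling, and no ring is closed. C5 is set by the catalyst, which must expose the Re face of C5 (the face on which C10, C6 and H run clockwise). C10 is set by the substrate: in 4 the bulky C5 substituent stands pseudoaxial to avoid A(1,2) strain with the C10 methyl, so the acrylate approaches C10 from the opposite face and C1 ends trans to C4 with the methyl cis to it. The step needs regiocontrol, which is secured because the enol silane is formed only toward C10, together with face selectivity at C5 and 1,2-induction at C10. Any silyloxycyclobutane formed by stepwise [2+2] closure of 4 with the acrylate should revert to the open adduct in the acidic work-up.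

Step 2
Reactants: 6 keto diester
Product: 7 methyl 3-[(1S,2R)-2-(1-methoxy-2-methyl-1-oxopropan-2-yl)-1,5-dimethyl-6-oxocyclohexyl]propanoate (C8-methyl keto diester, both C8 epimers)
Conditions: LiN(i-Pr)2 (1.0 equiv), THF, −78 °C; MeI, DMPU, −78 → −30 °C
Reagents that add atoms: iodomethane, CI
Why: Kinetic lithium enolate formation and SN2 methylation at C8, the only enolisable α-carbon of the ketone (C10 is quaternary); at −78 °C the ketone CH2 should be deprotonated faster than the ester CH2. The C8 configuration is immaterial because C8 becomes sp2 in step 6.

Step 3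
Reactants: 7 C8-methyl keto diester
Product: 8 bicyclic β-keto ester: trans-fused decalin (H-5α, CH3-10β) with C3 ketone, CO2Me on C2, gem-dimethyl C4, C9 ketone and C8 methyl (C2 and C8 epimers, C2–C3 partly enolised)
Conditions: LiN(i-Pr)2 (2.5 equiv), THF, −78 → 0 °C; aq. NH4Cl
Reagents that add atoms: none
Why: Dieckmann condensation in which the C2 ester enolate attacks the C3 ester, which has no α-hydrogen and can only be the electrophile. With excess amide both the ketone and the propanoate are held as enolates, so the unhindered propanoate carbonyl is not available for acylation by C8. The two chains are trans-diequatorial on ring B, so the six-membered closure gives the trans-decalin directly.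

Step 4
Reactants: 8 bicyclic β-keto ester
Product: 9 3,9-diketone: trans-fused 4,4,8,10-tetramethyldecalin-3,9-dione (H-5α, CH3-10β; C8 epimers)
Conditions: LiCl, DMSO, H2O, 150 °C
Reagents that add atoms: none
Why: Krapcho dealkoxycarbonylation: chloride demethylates the β-keto ester and the carboxylate loses CO2 through the C3 enolate. The conditions are neutral and should leave the ring fusion and both ketones intact.

Step 5
Reactants: 9 3,9-diketone
Product: 10 C3-ethylene ketal of 9 with free C9 ketone (C8 epimers)
Conditions: ethylene glycol, TsOH·H2O (cat.), benzene, reflux, Dean–Stark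
Reagents that add atoms: ethylene glycol, OCCO
Why: Acid-catalysed ketalisation under water removal. C3 has one CH2 neighbour and should react, whereas C9 lies between quaternary C10 and methyl-bearing C8 (a 2,2,6-trisubstituted cyclohexanone) and should be left free.

Step 6
Reactants: 10 C3-ketal C9-ketone
Product: 12 Δ7-9-enone: C7=C8 enone with C9 carbonyl, C8 methyl and C3 dioxolane (H-5α, CH3-10β), via enol silane 11 (not isolated)
Conditions: LiN(i-Pr)2, THF, −78 → 0 °C; Me3SiCl, Et3N, −78 °C → rt; then Pd(OAc)2 (1.1 equiv), MeCN, rt
Reagents that add atoms: none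
Why: Saegusa–Ito dehydrogenation: C8–H is the only α-hydrogen of the ketone, so enol silane 11 is formed without a regiochemical choice. Divalent palladium then gives the oxa-π-allyl species, and β-hydride loss from the ring carbon C7 gives the endocyclic 2-methyl enone, as is usual for 2-methylcycloalkenyl silyl ethers.

Step 7
Reactants: 13 4-methoxybenzyl alcohol; 14 tributyl(iodomethyl)stannane
Product: 15 tributyl[(4-methoxybenzyloxy)methyl]stannane
Conditions: NaH, THF/DMF, 0 °C; then 14, rt
Reagents that add atoms: none
Why: Williamson ether synthesis; the primary iodide next to tin is a good SN2 electrophile for the alkoxide.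

Step 8
Reactants: 12 Δ7-9-enone; 15 tributyl[(4-methoxybenzyloxy)methyl]stannane
Product: 17 tertiary allylic alcohol: C9 carbinol bearing CH2OPMB, C7=C8 alkene, C3 dioxolane (C9 epimers), via lithium reagent 16 (not isolated)
Conditions: 15, n-BuLi, THF, −78 °C; then 12, −78 → −40 °C; aq. NH4Cl
Reagents that add atoms: none
Why: Tin–lithium exchange gives the α-alkoxymethyllithium 16, which adds 1,2 to the enone carbonyl as small organolithium reagents do with 2,6,6-trisubstituted cyclohexenones. The C9 configuration is lost in step 9 and need not be controlled.

Step 9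
Reactants: 17 tertiary allylic alcohol
Product: 18 Δ8-7-enone PMB ether: C7 ketone, C8=C9 alkene with C8 methyl and C9 CH2OPMB, C3 dioxolane
Conditions: pyridinium chlorochromate C5H5NH[CrO3Cl], NaOAc, 4 Å MS, CH2Cl2, rt
Reagents that add atoms: pyridinium chlorochromate, [O-][Cr](=O)(=O)Cl.c1cc[nH+]cc1
Why: Babler–Dauben oxidative transposition: the chromate ester of the tertiary allylic alcohol undergoes a [3,3]-sigmatropic shift to C7, and the secondary chromate is oxidised to the enone by hexavalent chromium. The shift relieves crowding at C9 and gives the tetrasubstituted alkene; acetate buffer protects the ketal.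

Step 10
Reactants: 18 Δ8-7-enone PMB ether
Product: 19 Δ8-7-enone C11 alcohol: C7 ketone, C8=C9, C9 CH2OH, C3 dioxolane
Conditions: DDQ, CH2Cl2/pH 7 buffer, 0 °C
Reagents that add atoms: none
Why: Oxidative cleavage of the 4-methoxybenzyl ether through its benzylic oxocarbenium ion; the buffered medium should spare the dioxolane and the enone.

Step 11
Reactants: 19 Δ8-7-enone C11 alcohol; 20 umbelliferone (7-hydroxy-2H-chromen-2-one)
Product: 21 Δ8-7-enone aryl ether: as 19 with C11–O–C7 of the coumarin
Conditions: PPh3, DIAD, THF, 0 °C → rt
Reagents that add atoms: none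
Why: Mitsunobu etherification of a primary allylic alcohol with an acidic phenol. Direct SN2 displacement at C11 is expected because the SN2′ terminus C8 is fully substituted and part of the enone.

Step 12
Reactants: 21 Δ8-7-enone aryl ether
Product: 22 C7 tosylhydrazone of 21
Conditions: TsNHNH2, EtOH, 50 °C
Reagents that add atoms: 4-methylbenzenesulfonohydrazide, Cc1ccc(cc1)S(=O)(=O)NN
Why: Hydrazone condensation at the only free carbonyl (C3 is ketalised); conjugate addition is blocked because the β-carbon C9 is fully substituted, and the lactone carbonyl is much less electrophilic toward the hydrazide.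

Step 13
Reactants: 22 tosylhydrazone
Product: 25 C3-ethylene ketal of the target: C7=C8 alkene, H-9β, C9 CH2O-coumarin α, via N-boryl hydrazine 23 (not isolated), via allylic diazene 24 (not isolated)
Conditions: catecholborane, CHCl3, 0 °C; then NaOAc·3H2O, reflux
Reagents that add atoms: none
Why: Reductive 1,3-transposition of an α,β-unsaturated tosylhydrazone: the borane adds hydride to C7 and acetate then expels sulfinate to give diazene 24, which loses N2 in a retro-ene shift that delivers its hydrogen to C9 and moves the alkene to C7=C8. Hydride should enter C7 axially from the α face, as in the reduction of other angularly methylated bicyclic enone hydrazones, so the diazene is β and H-9 is delivered β, syn to the C10 methyl, leaving the side chain α. The hydrazone is reduced before any base is added, so vinylogous loss of the aryloxide from the hydrazone anion is avoided.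

Step 14
Reactants: 25 C3 ketal of the target
Product: 26 7-{[(1R,4aR,8aS)-2,5,5,8a-tetramethyl-6-oxo-1,4,4a,5,6,7,8,8a-octahydronaphthalen-1-yl]methoxy}-2H-chromen-2-one (target; 5R,9R,10S in drimane locants)
Conditions: PPTS, acetone/H2O, 60 °C
Reagents that add atoms: water, O
Why: Acetal hydrolysis under mild acid; the crowded ketal beside the gem-dimethyl carbon opens readily, and the trisubstituted alkene, the homoallylic aryl ether and the lactone should be stable to these conditions.

## Compound list

1 | 2-methylcyclohex-2-en-1-one | CC1=CCCCC1=O | starting material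
2 | 1-methoxy-2-methyl-1-(trimethylsilyloxy)prop-1-ene | COC(O[Si](C)(C)C)=C(C)C | starting material
3 | methyl acrylate | C=CC(=O)OC | starting material
4 | methyl 2-methyl-2-[(1R)-2-methyl-3-(trimethylsilyloxy)cyclohex-2-en-1-yl]propanoate | CC1=C(O[Si](C)(C)C)CCC[C@H]1C(C)(C)C(=O)OC | intermediate
5 | methyl 2-[(1R,2S)-2-[3-methoxy-3-(trimethylsilyloxy)prop-2-en-1-yl]-2-methyl-3-oxocyclohexyl]-2-methylpropanoate | COC(O[Si](C)(C)C)=CC[C@]1(C)C(=O)CCC[C@H]1C(C)(C)C(=O)OC | intermediate
6 | methyl 3-[(1S,2R)-2-(1-methoxy-2-methyl-1-oxopropan-2-yl)-1-methyl-6-oxocyclohexyl]propanoate | COC(=O)CC[C@]1(C)C(=O)CCC[C@H]1C(C)(C)C(=O)OC | intermediate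
7 | methyl 3-[(1S,2R)-2-(1-methoxy-2-methyl-1-oxopropan-2-yl)-1,5-dimethyl-6-oxocyclohexyl]propanoate (C8 epimers) | COC(=O)CC[C@]1(C)C(=O)C(C)CC[C@H]1C(C)(C)C(=O)OC | intermediate
8 | trans-decalin β-keto ester: C3 ketone, C2 CO2Me, 4,4-dimethyl, C9 ketone, C8 methyl, H-5α, CH3-10β | CC1CC[C@H]2C(C)(C)C(=O)C(C(=O)OC)C[C@]2(C)C1=O | intermediate
9 | trans-fused 4,4,8,10-tetramethyldecalin-3,9-dione, H-5α, CH3-10β | CC1CC[C@H]2C(C)(C)C(=O)CC[C@]2(C)C1=O | intermediate
10 | C3-ethylene ketal of 9, C9 ketone free | CC1CC[C@H]2C(C)(C)C3(OCCO3)CC[C@]2(C)C1=O | intermediate
11 | C9-trimethylsilyloxy C8=C9 enol ether of 10 | CC=1CC[C@H]2C(C)(C)C3(OCCO3)CC[C@]2(C)C=1O[Si](C)(C)C | intermediate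
12 | Δ7-9-enone with C8 methyl and C3 dioxolane | CC1=CC[C@H]2C(C)(C)C3(OCCO3)CC[C@]2(C)C1=O | intermediate
13 | 4-methoxybenzyl alcohol | COc1ccc(CO)cc1 | starting material
14 | tributyl(iodomethyl)stannane | CCCC[Sn](CCCC)(CCCC)CI | starting material
15 | tributyl[(4-methoxybenzyloxy)methyl]stannane | CCCC[Sn](CCCC)(CCCC)COCc1ccc(OC)cc1 | intermediate
16 | (4-methoxybenzyloxy)methyllithium | [Li]COCc1ccc(OC)cc1 | intermediate
17 | C9 tertiary allylic alcohol with C9 CH2OPMB, C7=C8, C3 dioxolane (C9 epimers) | CC1=CC[C@H]2C(C)(C)C3(OCCO3)CC[C@]2(C)C1(O)COCc1ccc(OC)cc1 | intermediate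
18 | Δ8-7-enone with C9 CH2OPMB and C3 dioxolane | CC=1C(=O)C[C@H]2C(C)(C)C3(OCCO3)CC[C@]2(C)C=1COCc1ccc(OC)cc1 | intermediate
19 | Δ8-7-enone with C9 CH2OH and C3 dioxolane | CC=1C(=O)C[C@H]2C(C)(C)C3(OCCO3)CC[C@]2(C)C=1CO | intermediate
20 | umbelliferone (7-hydroxy-2H-chromen-2-one) | Oc1ccc2ccc(=O)oc2c1 | starting material
21 | Δ8-7-enone with C9 CH2O-(2-oxo-2H-chromen-7-yl) and C3 dioxolane | CC=1C(=O)C[C@H]2C(C)(C)C3(OCCO3)CC[C@]2(C)C=1COc1ccc2ccc(=O)oc2c1 | intermediate
22 | C7 tosylhydrazone of 21 | CC=1C(=NNS(=O)(=O)c3ccc(C)cc3)C[C@H]2C(C)(C)C3(OCCO3)CC[C@]2(C)C=1COc1ccc2ccc(=O)oc2c1 | intermediate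
23 | 7β-[N-(1,3,2-benzodioxaborol-2-yl)-N′-tosylhydrazino] Δ8 compound, H-7α | CC=1[C@@H](N(NS(=O)(=O)c3ccc(C)cc3)B3Oc4ccccc4O3)C[C@H]2C(C)(C)C3(OCCO3)CC[C@]2(C)C=1COc1ccc2ccc(=O)oc2c1 | intermediate
24 | 7β-diazenyl Δ8 compound (allylic diazene) | CC=1[C@@H](N=N)C[C@H]2C(C)(C)C3(OCCO3)CC[C@]2(C)C=1COc1ccc2ccc(=O)oc2c1 | intermediate
25 | C3-ethylene ketal of the target (Δ7, H-9β, H-5α, CH3-10β) | CC1=CC[C@H]2C(C)(C)C3(OCCO3)CC[C@]2(C)[C@@H]1COc1ccc2ccc(=O)oc2c1 | intermediate
26 | 7-{[(1R,4aR,8aS)-2,5,5,8a-tetramethyl-6-oxo-1,4,4a,5,6,7,8,8a-octahydronaphthalen-1-yl]methoxy}-2H-chromen-2-one | CC1=CC[C@H]2C(C)(C)C(=O)CC[C@]2(C)[C@@H]1COc1ccc2ccc(=O)oc2c1 | target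

## Step count and least certain steps

Total: 14 steps. Longest linear sequence: 13 steps (steps 1–6 and 8–14); step 7 is a one-step side branch.

**Step 1 (key step).**
- Most likely failure: weak face discrimination at C5. The α-methyl group of 1 removes the α-C–H contact that helps to fix simple cycloalkenones on the boron catalyst, and it slows the catalysed addition, so the achiral silyl-cation pathway may gain ground.
- Second failure mode: the acrylate addition may stall at the crowded tetrasubstituted enol silane or be diverted into cyclobutane formation.
- Fallback, from 2 to 4: (R)-3,3-diphenyl-1-(2-methylphenyl)tetrahydro-1H,3H-pyrrolo[1,2-c][1,3,2]oxazaborole·HNTf2 is used on cyclohex-2-en-1-one F1, the enone class for which this addition is established, to give methyl 2-methyl-2-[(1R)-3-(trimethylsilyloxy)cyclohex-2-en-1-yl]propanoate F2. MeLi cleaves the silyl ether to the lithium enolate F3, and MeI methylates it at C10 to give methyl 2-methyl-2-[(1R)-2-methyl-3-oxocyclohexyl]propanoate F4 (C10 epimers). Equilibrating silylation (Me3SiCl, NaI, Et3N, MeCN) converts F4 into the more substituted enol silane, which is 4. Compound 4 is then isolated and treated with 3 and Me3SiNTf2 in a separate operation, free of phosphine oxide and boron catalyst, to reach 6.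

**Step 13.**
- Most likely failure: hydride addition to C7 from both faces, which would erode the C9 configuration, because the α preference rests only on axial approach past H-5.
- Fallback, from 21 to 24 (and on to 25): the C7 carbonyl is reduced under catalyst control with (S)-3,3-diphenyl-1-methyltetrahydro-1H,3H-pyrrolo[1,2-c][1,3,2]oxazaborole and catecholborane, with the alkenyl carbon C8 acting as the large group, to give the 7α-allylic alcohol F5. Its epimer, if formed, can be separated at this carbinol stage. Mitsunobu displacement with 2-nitrobenzenesulfonohydrazide (PPh3, DEAD, −30 °C) inverts C7 and gives the 7β-(1-sulfonylhydrazino) compound F6. On warming F6 loses the sulfinic acid to give diazene 24, which continues to 25 as in the main route.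

**Step 9.**
- Most likely failure: ionisation of the crowded tertiary allylic alcohol to a diene, or opening of the dioxolane, under the acidic chromium reagent before the chromate ester can rearrange.
- Fallback, from 17 to 18: the hydroxyl is transposed without oxidation by catalytic O3ReOSiPh3 in Et2O at low temperature. The equilibrium should favour the tetrasubstituted alkene and give the secondary C7 allylic alcohol F7 (C7 epimers). F7 is then oxidised with MnO2 to 18.

**Step 5.**
- Most likely failure: insufficient discrimination between the two hindered ketones, so that C3 reacts too slowly or C9 begins to ketalise under forcing conditions.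
- Fallback, from 9 to 12 (replaces steps 5 and 6): both ketones are converted with excess LiN(i-Pr)2/Me3SiCl into the bis(enol silane) F8 (C2=C3 and C8=C9; both regiochemistries are forced by the quaternary neighbours). Pd(OAc)2 (2.2 equiv) gives the dienedione F9 (C1=C2–C3=O and C7=C8–C9=O). Hydrogenation with RhCl(PPh3)3 saturates only the disubstituted C1=C2 alkene and gives the enedione F10. Ketalisation then has to distinguish a saturated ketone from a hindered conjugated one and gives 12.

## Further compounds

F1 | step 1 | cyclohex-2-en-1-one | O=C1C=CCCC1
F2 | step 1 | methyl 2-methyl-2-[(1R)-3-(trimethylsilyloxy)cyclohex-2-en-1-yl]propanoate | C1=C(O[Si](C)(C)C)CCC[C@H]1C(C)(C)C(=O)OC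
F3 | step 1 | lithium enolate of methyl 2-methyl-2-[(1R)-3-oxocyclohexyl]propanoate (C9=C10 enolate) | C1=C(O[Li])CCC[C@H]1C(C)(C)C(=O)OC
F4 | step 1 | methyl 2-methyl-2-[(1R)-2-methyl-3-oxocyclohexyl]propanoate (C10 epimers) | CC1C(=O)CCC[C@H]1C(C)(C)C(=O)OC
F5 | step 13 | 7α-hydroxy Δ8 compound with C9 CH2O-coumarin and C3 dioxolane | CC=1[C@H](O)C[C@H]2C(C)(C)C3(OCCO3)CC[C@]2(C)C=1COc1ccc2ccc(=O)oc2c1
F6 | step 13 | 7β-[1-(2-nitrobenzenesulfonyl)hydrazino] Δ8 compound | CC=1[C@@H](N(N)S(=O)(=O)c3ccccc3[N+](=O)[O-])C[C@H]2C(C)(C)C3(OCCO3)CC[C@]2(C)C=1COc1ccc2ccc(=O)oc2c1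
F7 | step 9 | C7 allylic alcohol with C8=C9, C9 CH2OPMB and C3 dioxolane (C7 epimers) | CC=1C(O)C[C@H]2C(C)(C)C3(OCCO3)CC[C@]2(C)C=1COCc1ccc(OC)cc1
F8 | step 5 | 3,9-bis(trimethylsilyloxy) C2=C3, C8=C9 diene of 9 | CC=1CC[C@H]2C(C)(C)C(O[Si](C)(C)C)=CC[C@]2(C)C=1O[Si](C)(C)C
F9 | step 5 | Δ1,Δ7-3,9-dienedione | CC1=CC[C@H]2C(C)(C)C(=O)C=C[C@]2(C)C1=O
F10 | step 5 | Δ7-3,9-enedione | CC1=CC[C@H]2C(C)(C)C(=O)CC[C@]2(C)C1=O
A1 | alternative 1 | 7-ethenyl-6,6,8-trimethyl-1,4-dioxaspiro[4.5]dec-7-ene | C=CC1=C(C)CCC2(OCCO2)C1(C)C
A2 | alternative 1 | (S)-4-benzyl-3-[(E)-but-2-enoyl]oxazolidin-2-one | C/C=C/C(=O)N1[C@@H](Cc2ccccc2)COC1=O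
A3 | alternative 1 | Δ5 bicycle with C9 acyl oxazolidinone, C8 methyl and C3 dioxolane | C[C@H]1CC=C2C(C)(C)C3(OCCO3)CC[C@]2(C)[C@@H]1C(=O)N1[C@@H](Cc2ccccc2)COC1=O
A4 | alternative 2 | methyl (2Z,8E,10Z)-6,10-bis(tert-butyldimethylsilyloxy)-3,7,7-trimethyldodeca-2,8,10-trienoate, C6 configured as in A5 | C/C=C(O[Si](C)(C)C(C)(C)C)/C=C/C(C)(C)[C@@H](O[Si](C)(C)C(C)(C)C)CC/C(C)=C\C(=O)OC
A5 | alternative 2 | trans-fused bicycle with C7 silyl enol ether, C3 silyl ether and C11 methyl ester | C[C@H]1C(O[Si](C)(C)C(C)(C)C)=C[C@H]2C(C)(C)[C@@H](O[Si](C)(C)C(C)(C)C)CC[C@]2(C)[C@@H]1C(=O)OC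
A6 | alternative 3 | methyl (Z)-1-(tert-butyldimethylsilyloxy)-5-(3-hydroxy-2,6-dimethylphenyl)-3-methylpent-3-en-2-yl carbonate | COC(=O)OC(CO[Si](C)(C)C(C)(C)C)/C(C)=C\Cc1c(C)ccc(O)c1C
A7 | alternative 3 | bicyclic cross-conjugated dienone with C9 and C10 set, C9 CH2OTBS | CC1=CCC2=C(C)C(=O)C=C[C@]2(C)[C@@H]1CO[Si](C)(C)C(C)(C)C
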